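**Plan**
- Retrosynthetic cuts: the aryl–O–CH2 ether bond (Mitsunobu), the side-chain bond CH2–C(CH3)= (Negishi), C4–C5 of the bicycle (oxocarbenium–alkene cyclization ended by a 1,2-hydride shift) and C1–C8 (Ireland–Claisen).
- Enabling feature, with the core numbered as 1,5-dimethyl-6-oxabicyclo[3.2.1]octan-2-ol: C5 is the tertiary ether carbon of the oxolane ring O6–C7–C1–C8–C5, and the carbinol C2 on the C1 arm lies three bonds from it (C2–C3–C4–C5). This is the imprint of a C1-bound vinyl carbinol adding through its terminal carbon to a C5 oxocarbenium ion.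
- Forward order: allylic ester, C1–C8 by Ireland–Claisen, oxolane ring (lactone, then 2-methoxy-2-methyl ketal), vinyl carbinol on C1, cyclohexane ring by C4–C5 closure, side chain by Negishi coupling, coumarin ether last.
- Stereochemistry: a CBS reduction gives the (S)-carbinol, whose chirality is relayed through a chair transition state to C1 and C8; a Shi epoxidation fixes C2 of the cyclization substrate; C5 follows from the tether; the C2 alcohol comes from axial hydride delivery; the E alkene comes from the enol triflate geometry.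

Key step: step 10

Remark on the chemistry: ring atoms are numbered C1–C5, O6, C7, C8 as in the target core from compound 8 onwards. The ketal carbon C5 of 11–16 is carried as both anomers (left undefined in the SMILES), because it becomes planar in step 10.

**Step 1**
Reactants: 1 1-[(tert-butyldimethylsilyl)oxy]propan-2-one; 2 N-methoxy-N-methyl-2-(triphenyl-λ5-phosphanylidene)acetamide
Product: 3 (2E)-4-[(tert-butyldimethylsilyl)oxy]-N-methoxy-N,3-dimethylbut-2-enamide
Conditions: toluene, 110 °C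
Reagents that add atoms: none
Why: Wittig olefination of an α-silyloxy ketone (activated by the α-oxygen) with an amide-stabilised ylide, which under thermodynamic control should place the amide trans to the larger CH2OSi group (E).

**Step 2**
Reactants: 3 (2E)-4-[(tert-butyldimethylsilyl)oxy]-N-methoxy-N,3-dimethylbut-2-enamide
Product: 4 (3E)-5-[(tert-butyldimethylsilyl)oxy]-4-methylpent-3-en-2-one
Conditions: MeMgBr (1.5 equiv), THF, 0 °C; then H2O
Reagents that add atoms: methylmagnesium bromide, C[Mg]Br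
Why: Weinreb ketone synthesis, in which the chelated tetrahedral adduct stops at the methyl ketone and the β,β-disubstituted enamide should react by 1,2-addition only.

**Step 3**
Reactants: 4 (3E)-5-[(tert-butyldimethylsilyl)oxy]-4-methylpent-3-en-2-one
Product: 5 (2S,3E)-5-[(tert-butyldimethylsilyl)oxy]-4-methylpent-3-en-2-ol
Conditions: (R)-Me-CBS (0.2 equiv), catecholborane, toluene, −78 °C; then aq. NaOH
Reagents that add atoms: none
Why: CBS reduction of a methyl alkenyl ketone with the alkenyl group as the large substituent; since the (S)-oxazaborolidine gives (R)-carbinols from such ketones, the (R)-catalyst should give the (S)-carbinol, and catecholborane avoids hydroboration of the alkene.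

**Step 4**
Reactants: 5 (2S,3E)-5-[(tert-butyldimethylsilyl)oxy]-4-methylpent-3-en-2-ol; 6 4-(benzyloxy)butanoic acid
Product: 7 (2S,3E)-5-[(tert-butyldimethylsilyl)oxy]-4-methylpent-3-en-2-yl 4-(benzyloxy)butanoate
Conditions: DCC, DMAP (cat.), CH2Cl2, 0 → 25 °C
Reagents that add atoms: none
Why: Steglich esterification of a secondary allylic alcohol, which leaves the carbinol configuration untouched.

**Step 5**
Reactants: 7 (2S,3E)-5-[(tert-butyldimethylsilyl)oxy]-4-methylpent-3-en-2-yl 4-(benzyloxy)butanoate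
Product: 10 (3R,4R)-3-[2-(benzyloxy)ethyl]-4-methyl-4-[(1E)-prop-1-en-1-yl]oxolan-2-one, via silyl ketene acetal 8 (not isolated), via hexenoic acid 9 (not isolated)
Conditions: LiN(i-Pr)2, THF, −78 °C; Me3SiCl, −78 → 60 °C; then 2 M HCl (aq.), 25 °C
Reagents that add atoms: none
Why: Ireland–Claisen rearrangement, in which kinetic deprotonation in THF gives the enolate with the chain trans to O–Li (cis to the allylic oxygen) and the chair transition state with the carbinol methyl equatorial relays the (S) centre to C1 (alkene methyl axial) and C8 (chain axial) and leaves an E-propenyl group; aqueous HCl then cleaves the silyl ester and the primary silyl ether, and the γ-hydroxy acid closes to the lactone with the C8 chain cis to the C1 methyl group.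

**Step 6**
Reactants: 10 (3R,4R)-3-[2-(benzyloxy)ethyl]-4-methyl-4-[(1E)-prop-1-en-1-yl]oxolan-2-one
Product: 12 (3R,4R)-3-[2-(benzyloxy)ethyl]-2-methoxy-2,4-dimethyl-4-[(1E)-prop-1-en-1-yl]oxolane, via lactol 11 (not isolated)
Conditions: MeLi (1.05 equiv), THF, −78 °C; AcOH; then MeOH, PPTS, 25 °C
Reagents that add atoms: methyllithium, [Li]C; methanol, CO
Why: Single addition of MeLi to a γ-lactone (the lithium lactolate is stable at −78 °C) followed by acid-catalysed mixed-ketal formation in methanol; the new centre C5 is inconsequential, and the mild acid should not form the enol ether that would touch C8.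

**Step 7**
Reactants: 12 (3R,4R)-3-[2-(benzyloxy)ethyl]-2-methoxy-2,4-dimethyl-4-[(1E)-prop-1-en-1-yl]oxolane
Product: 13 (3R,4R)-3-[2-(benzyloxy)ethyl]-2-methoxy-2,4-dimethyl-4-[(2S,3S)-3-methyloxiran-2-yl]oxolane
Conditions: ent-Shi ketone (L-fructose-derived, 0.3 equiv), KHSO5 (as the triple salt 2KHSO5·KHSO4·K2SO4), K2CO3, Bu4NHSO4, MeCN/(MeO)2CH2–aq. Na2B4O7 buffer (pH 10.5), 0 °C
Reagents that add atoms: potassium peroxymonosulfate, [K+].[O-]S(=O)(=O)OO
Why: Shi asymmetric epoxidation (chiral dioxirane, spiro transition state), for which E-1,2-disubstituted alkenes are the best substrates; the D-fructose-derived ketone gives (R,R)-epoxides, so its enantiomer should give the (2S,3S)-epoxide under reagent control, and the basic buffer leaves the ketal intact.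

**Step 8**
Reactants: 13 (3R,4R)-3-[2-(benzyloxy)ethyl]-2-methoxy-2,4-dimethyl-4-[(2S,3S)-3-methyloxiran-2-yl]oxolane
Product: 15 (1R)-1-{(3R,4R)-4-[2-(benzyloxy)ethyl]-5-methoxy-3,5-dimethyloxolan-3-yl}prop-2-en-1-ol, via hydroxy selenide 14 (not isolated)
Conditions: (PhSe)2, NaBH4, EtOH, 78 °C; then H2O2 (30 %), pyridine, THF, 0 → 25 °C
Reagents that add atoms: none
Why: Epoxide-to-allylic-alcohol transposition by selenide opening and selenoxide elimination, in which PhSe− attacks C3 (SN2; C2 is neopentylic) and the selenoxide eliminates syn towards the methyl group and away from the carbinol, so the C2–O bond and its configuration from step 7 are untouched.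

**Step 9**
Reactants: 15 (1R)-1-{(3R,4R)-4-[2-(benzyloxy)ethyl]-5-methoxy-3,5-dimethyloxolan-3-yl}prop-2-en-1-ol
Product: 16 triethyl{[(1R)-1-{(3R,4R)-4-[2-(benzyloxy)ethyl]-5-methoxy-3,5-dimethyloxolan-3-yl}prop-2-en-1-yl]oxy}silane
Conditions: Et3SiCl, imidazole, DMAP (cat.), DMF, 25 °C
Reagents that add atoms: chlorotriethylsilane, CC[Si](Cl)(CC)CC
Why: Silylation of the secondary alcohol with silyl chloride and imidazole, basic conditions that cannot ionise the ketal and change no stereocentre.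

**Step 10**
Reactants: 16 triethyl{[(1R)-1-{(3R,4R)-4-[2-(benzyloxy)ethyl]-5-methoxy-3,5-dimethyloxolan-3-yl}prop-2-en-1-yl]oxy}silane
Product: 17 (1R,5S,8R)-8-[2-(benzyloxy)ethyl]-1,5-dimethyl-6-oxabicyclo[3.2.1]octan-2-one
Conditions: Me3SiOTf (0.3 equiv), 2,6-di-tert-butyl-4-methylpyridine (0.1 equiv), CH2Cl2, −78 → −30 °C; Et3N
Reagents that add atoms: none
Why: Me3SiOTf removes methoxide from either anomer of 16 to give the five-membered oxocarbenium ion C5=O6+, the terminal vinyl carbon C4 bonds to C5, and the developing secondary cation at C3 is discharged by a 1,2-shift of the C2 hydrogen, the resulting silyloxycarbenium ion handing Et3Si+ to triflate (which ionises the next ketal) to leave the C2 ketone. The closest known reaction type is the Prins–pinacol cascade of acetals that carry an allylic silyl ether, here with hydrogen instead of carbon as the migrating group. The cyclohexane ring C1–C2–C3–C4–C5–C8 closes in a 6-endo mode with respect to the alkene (bond to the terminal carbon, cation at the internal one) and exo with respect to C5=O6, which gives the bridged 6-oxabicyclo[3.2.1]octane. The only new stereocentre, C5, is fixed by the tether: the arm on C1 can reach C5 solely from its own face of the oxolane, so the C4–C5 bond must form cis to C1–C2, while C1 and C8 pass through unchanged and C2 becomes a carbonyl. The step needs attack through C4 and not C3 (secured by six- over five-membered ring closure and a secondary over a primary cation) and hydride shift rather than ring-bond migration or capture by oxygen (secured by the (R) configuration at C2, which in the chair-like transition state puts C2–H axial and parallel to the empty orbital at C3 and the silyloxy group equatorial, and by the non-nucleophilic triflate counter-ion). The C8 chain, trans to the reacting arm, ends up equatorial, and its benzyloxy oxygen should add to C5 only reversibly at these temperatures.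

**Step 11**
Reactants: 17 (1R,5S,8R)-8-[2-(benzyloxy)ethyl]-1,5-dimethyl-6-oxabicyclo[3.2.1]octan-2-one
Product: 18 (1R,5S,8R)-8-(2-hydroxyethyl)-1,5-dimethyl-6-oxabicyclo[3.2.1]octan-2-one
Conditions: H2 (1 atm), Pd/C, EtOAc, 25 °C
Reagents that add atoms: none
Why: Hydrogenolysis of the benzyl ether, under which the ketone and the ether bridge are inert.

**Step 12**
Reactants: 18 (1R,5S,8R)-8-(2-hydroxyethyl)-1,5-dimethyl-6-oxabicyclo[3.2.1]octan-2-one
Product: 19 (1R,5S,8R)-8-(2-iodoethyl)-1,5-dimethyl-6-oxabicyclo[3.2.1]octan-2-one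
Conditions: PPh3, I2, imidazole, CH2Cl2, 0 → 25 °C
Reagents that add atoms: iodine, II
Why: Appel-type iodination (iodophosphonium activation, SN2 at the primary carbon), compatible with the ketone.

**Step 13**
Reactants: 20 ethyl 3-oxobutanoate
Product: 21 ethyl (2E)-3-{[(trifluoromethyl)sulfonyl]oxy}but-2-enoate
Conditions: Tf2O, Me4NOH (aq.), hexanes, 5 °C
Reagents that add atoms: trifluoromethanesulfonic anhydride, O=S(=O)(OS(=O)(=O)C(F)(F)F)C(F)(F)F
Why: O-triflation of the β-keto ester enolate, in which the non-chelating tetramethylammonium counter-ion should favour the enolate with its oxygen anti to the ester and hence the E-enol triflate.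

**Step 14**
Reactants: 19 (1R,5S,8R)-8-(2-iodoethyl)-1,5-dimethyl-6-oxabicyclo[3.2.1]octan-2-one; 21 ethyl (2E)-3-{[(trifluoromethyl)sulfonyl]oxy}but-2-enoate
Product: 23 ethyl (2E)-5-[(1R,5S,8R)-1,5-dimethyl-2-oxo-6-oxabicyclo[3.2.1]octan-8-yl]-3-methylpent-2-enoate, via alkylzinc iodide 22 (not isolated)
Conditions: Zn dust, LiCl, THF, 40 °C; then 21, PdCl2(dppf) (5 mol %), THF/NMP, 25 → 50 °C
Reagents that add atoms: none
Why: LiCl-promoted zinc insertion into the primary C–I bond tolerates the ketone, and the Negishi coupling (zerovalent palladium formed in situ) joins the sp3 carbon to the alkenyl carbon with retention of the triflate geometry, the wide-bite-angle dppf ligand favouring reductive elimination over β-hydride elimination.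

**Step 15**
Reactants: 23 ethyl (2E)-5-[(1R,5S,8R)-1,5-dimethyl-2-oxo-6-oxabicyclo[3.2.1]octan-8-yl]-3-methylpent-2-enoate
Product: 24 ethyl (2E)-5-[(1R,2R,5S,8R)-2-hydroxy-1,5-dimethyl-6-oxabicyclo[3.2.1]octan-8-yl]-3-methylpent-2-enoate
Conditions: NaBH4, EtOH, 0 °C
Reagents that add atoms: none
Why: Ketone reduction by a small hydride donor, in which axial attack on the chair cyclohexanone from the face opposite the O6–C7 bridge (the other face is screened by the axial C7 on C1) should give the equatorial (2R)-alcohol while the enoate is not touched.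

**Step 16**
Reactants: 24 ethyl (2E)-5-[(1R,2R,5S,8R)-2-hydroxy-1,5-dimethyl-6-oxabicyclo[3.2.1]octan-8-yl]-3-methylpent-2-enoate
Product: 25 (1R,2R,5S,8R)-8-[(3E)-5-hydroxy-3-methylpent-3-en-1-yl]-1,5-dimethyl-6-oxabicyclo[3.2.1]octan-2-ol
Conditions: i-Bu2AlH (3.5 equiv), CH2Cl2, −78 → 0 °C
Reagents that add atoms: none
Why: 1,2-Reduction of the enoate to the allylic alcohol with i-Bu2AlH, which preserves the alkene geometry and the C2 alcohol (present as its aluminium alkoxide).

**Step 17**
Reactants: 25 (1R,2R,5S,8R)-8-[(3E)-5-hydroxy-3-methylpent-3-en-1-yl]-1,5-dimethyl-6-oxabicyclo[3.2.1]octan-2-ol; 26 7-hydroxy-2H-chromen-2-one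
Product: 27 7-{[(2E)-5-[(1R,2R,5S,8R)-2-hydroxy-1,5-dimethyl-6-oxabicyclo[3.2.1]octan-8-yl]-3-methylpent-2-en-1-yl]oxy}-2H-chromen-2-one
Conditions: PPh3, DIAD, THF, 0 → 25 °C
Reagents that add atoms: none
Why: Mitsunobu etherification with the acidic phenol by SN2 at the primary allylic carbon; the secondary C2 alcohol, neopentylic and flanked by the quaternary C1, should not be activated.

**Compound list**
1 | 1-[(tert-butyldimethylsilyl)oxy]propan-2-one | CC(=O)CO[Si](C)(C)C(C)(C)C | starting material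
2 | N-methoxy-N-methyl-2-(triphenyl-λ5-phosphanylidene)acetamide | CON(C)C(=O)C=P(c1ccccc1)(c1ccccc1)c1ccccc1 | starting material
3 | (2E)-4-[(tert-butyldimethylsilyl)oxy]-N-methoxy-N,3-dimethylbut-2-enamide | CON(C)C(=O)/C=C(\C)CO[Si](C)(C)C(C)(C)C | intermediate
4 | (3E)-5-[(tert-butyldimethylsilyl)oxy]-4-methylpent-3-en-2-one | CC(=O)/C=C(\C)CO[Si](C)(C)C(C)(C)C | intermediate
5 | (2S,3E)-5-[(tert-butyldimethylsilyl)oxy]-4-methylpent-3-en-2-ol | C[C@H](O)/C=C(\C)CO[Si](C)(C)C(C)(C)C | intermediate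
6 | 4-(benzyloxy)butanoic acid | OC(=O)CCCOCc1ccccc1 | starting material
7 | (2S,3E)-5-[(tert-butyldimethylsilyl)oxy]-4-methylpent-3-en-2-yl 4-(benzyloxy)butanoate | C[C@H](OC(=O)CCCOCc1ccccc1)/C=C(\C)CO[Si](C)(C)C(C)(C)C | intermediate
8 | trimethylsilyl ketene acetal of 7, CH2CH2OBn chain cis to the allylic oxygen | C[C@H](O/C(O[Si](C)(C)C)=C\CCOCc1ccccc1)/C=C(\C)CO[Si](C)(C)C(C)(C)C | intermediate
9 | (2R,3R,4E)-2-[2-(benzyloxy)ethyl]-3-{[(tert-butyldimethylsilyl)oxy]methyl}-3-methylhex-4-enoic acid | C/C=C/[C@@](C)(CO[Si](C)(C)C(C)(C)C)[C@@H](CCOCc1ccccc1)C(=O)O | intermediate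
10 | (3R,4R)-3-[2-(benzyloxy)ethyl]-4-methyl-4-[(1E)-prop-1-en-1-yl]oxolan-2-one | C/C=C/[C@@]1(C)COC(=O)[C@@H]1CCOCc1ccccc1 | intermediate
11 | (3R,4R)-3-[2-(benzyloxy)ethyl]-2,4-dimethyl-4-[(1E)-prop-1-en-1-yl]oxolan-2-ol, both anomers | C/C=C/[C@@]1(C)COC(C)(O)[C@@H]1CCOCc1ccccc1 | intermediate
12 | (3R,4R)-3-[2-(benzyloxy)ethyl]-2-methoxy-2,4-dimethyl-4-[(1E)-prop-1-en-1-yl]oxolane, both anomers | C/C=C/[C@@]1(C)COC(C)(OC)[C@@H]1CCOCc1ccccc1 | intermediate
13 | (3R,4R)-3-[2-(benzyloxy)ethyl]-2-methoxy-2,4-dimethyl-4-[(2S,3S)-3-methyloxiran-2-yl]oxolane | C[C@@H]1O[C@H]1[C@@]1(C)COC(C)(OC)[C@@H]1CCOCc1ccccc1 | intermediate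
14 | (1S,2R)-1-{(3R,4R)-4-[2-(benzyloxy)ethyl]-5-methoxy-3,5-dimethyloxolan-3-yl}-2-(phenylselanyl)propan-1-ol | C[C@@H]([Se]c1ccccc1)[C@@H](O)[C@@]1(C)COC(C)(OC)[C@@H]1CCOCc1ccccc1 | intermediate
15 | (1R)-1-{(3R,4R)-4-[2-(benzyloxy)ethyl]-5-methoxy-3,5-dimethyloxolan-3-yl}prop-2-en-1-ol | C=C[C@@H](O)[C@@]1(C)COC(C)(OC)[C@@H]1CCOCc1ccccc1 | intermediate
16 | triethyl{[(1R)-1-{(3R,4R)-4-[2-(benzyloxy)ethyl]-5-methoxy-3,5-dimethyloxolan-3-yl}prop-2-en-1-yl]oxy}silane | C=C[C@@H](O[Si](CC)(CC)CC)[C@@]1(C)COC(C)(OC)[C@@H]1CCOCc1ccccc1 | intermediate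
17 | (1R,5S,8R)-8-[2-(benzyloxy)ethyl]-1,5-dimethyl-6-oxabicyclo[3.2.1]octan-2-one | C(OCC[C@@H]1[C@]2(C)CO[C@@]1(C)CCC2=O)c1ccccc1 | intermediate
18 | (1R,5S,8R)-8-(2-hydroxyethyl)-1,5-dimethyl-6-oxabicyclo[3.2.1]octan-2-one | OCC[C@@H]1[C@]2(C)CO[C@@]1(C)CCC2=O | intermediate
19 | (1R,5S,8R)-8-(2-iodoethyl)-1,5-dimethyl-6-oxabicyclo[3.2.1]octan-2-one | ICC[C@@H]1[C@]2(C)CO[C@@]1(C)CCC2=O | intermediate
20 | ethyl 3-oxobutanoate | CCOC(=O)CC(C)=O | starting material
21 | ethyl (2E)-3-{[(trifluoromethyl)sulfonyl]oxy}but-2-enoate | CCOC(=O)/C=C(\C)OS(=O)(=O)C(F)(F)F | intermediate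
22 | {2-[(1R,5S,8R)-1,5-dimethyl-2-oxo-6-oxabicyclo[3.2.1]octan-8-yl]ethyl}(iodo)zinc | I[Zn]CC[C@@H]1[C@]2(C)CO[C@@]1(C)CCC2=O | intermediate
23 | ethyl (2E)-5-[(1R,5S,8R)-1,5-dimethyl-2-oxo-6-oxabicyclo[3.2.1]octan-8-yl]-3-methylpent-2-enoate | CCOC(=O)/C=C(\C)CC[C@@H]1[C@]2(C)CO[C@@]1(C)CCC2=O | intermediate
24 | ethyl (2E)-5-[(1R,2R,5S,8R)-2-hydroxy-1,5-dimethyl-6-oxabicyclo[3.2.1]octan-8-yl]-3-methylpent-2-enoate | CCOC(=O)/C=C(\C)CC[C@@H]1[C@]2(C)CO[C@@]1(C)CC[C@H]2O | intermediate
25 | (1R,2R,5S,8R)-8-[(3E)-5-hydroxy-3-methylpent-3-en-1-yl]-1,5-dimethyl-6-oxabicyclo[3.2.1]octan-2-ol | C/C(=C\CO)CC[C@@H]1[C@]2(C)CO[C@@]1(C)CC[C@H]2O | intermediate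
26 | 7-hydroxy-2H-chromen-2-one | Oc1ccc2ccc(=O)oc2c1 | starting material
27 | 7-{[(2E)-5-[(1R,2R,5S,8R)-2-hydroxy-1,5-dimethyl-6-oxabicyclo[3.2.1]octan-8-yl]-3-methylpent-2-en-1-yl]oxy}-2H-chromen-2-one | C/C(=C\COc1ccc2ccc(=O)oc2c1)CC[C@@H]1[C@]2(C)CO[C@@]1(C)CC[C@H]2O | target

**Step count**
Total: 17 steps. Longest linear sequence: 16 steps (steps 1–12 and 14–17, from 1); step 13 is a one-step side branch.

**Steps most likely to fail**

1. Step 10. The inductively deactivated vinyl group may add too slowly. Then loss of a proton from the oxocarbenium ion (enol ether formation, with scrambling at C8) or capture of C5 by the benzyloxy oxygen with loss of benzyl could take over, as could interception of the C3 cation by the silyloxy oxygen or by ring-bond migration. The fallback forms the same C4–C5 bond by a radical with reversed polarity. It sets out from 16: PhSeH and BF3·OEt2 (CH2Cl2, −78 °C) exchange the methoxy group to give the phenylselanyl ketal F1, Bu4NF removes the silyl group to give the allylic alcohol F2, and oxidation (SO3·pyridine, DMSO, i-Pr2NEt) gives the vinyl ketone F3. Bu3SnH and AIBN (benzene, 80 °C, slow addition) should then generate the tertiary α-oxy radical at C5, which adds 6-endo to the terminal enone carbon C4; the α-keto radical takes hydrogen from the stannane, and the route is rejoined at 17.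

2. Step 7. The dioxirane has to override the facial bias of the neighbouring quaternary centre C1 on a hindered alkene, so poor facial selectivity, slow oxidation and decay of the ketone catalyst are possible. The fallback builds the carbinol by carbonyl addition instead of epoxide transposition. It sets out from 12: ozonolysis (O3, CH2Cl2/MeOH, −78 °C; PPh3) gives the aldehyde F4, and CH2=CHMgBr (THF, −78 °C) gives 15 together with its C2 epimer F5. After separation, F5 is oxidized (SO3·pyridine, DMSO) to the vinyl ketone F6 and reduced again with (S)-Me-CBS and catecholborane (quaternary carbon as the large group) to 15. The route is rejoined at 15, and steps 7 and 8 are both bypassed.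

3. Step 14. Zinc insertion beside the enolisable ketone may be sluggish, or the alkylzinc may be protonated; β-hydride elimination and loss of alkene geometry at the alkenylpalladium stage are further risks. The fallback is a B-alkyl Suzuki–Miyaura coupling after the ketone has been reduced and masked, which allows a lithium-derived borinate. It sets out from 17: NaBH4 (EtOH, 0 °C) gives the alcohol F7, t-BuMe2SiOTf and 2,6-lutidine the silyl ether F8, hydrogenolysis (H2, Pd/C) the primary alcohol F9, and PPh3/I2/imidazole the iodide F10. Treatment with t-BuLi (Et2O, −78 °C), then B-methoxy-9-BBN, then 21 with PdCl2(dppf) and K3PO4 (DMF/H2O) gives the silyl-protected enoate F11. HF·pyridine rejoins the route at 24.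

**Further compounds**
F1 | step 10 | triethyl{[(1R)-1-{(3R,4R)-4-[2-(benzyloxy)ethyl]-3,5-dimethyl-5-(phenylselanyl)oxolan-3-yl}prop-2-en-1-yl]oxy}silane | C=C[C@@H](O[Si](CC)(CC)CC)[C@@]1(C)COC(C)([Se]c2ccccc2)[C@@H]1CCOCc1ccccc1
F2 | step 10 | (1R)-1-{(3R,4R)-4-[2-(benzyloxy)ethyl]-3,5-dimethyl-5-(phenylselanyl)oxolan-3-yl}prop-2-en-1-ol | C=C[C@@H](O)[C@@]1(C)COC(C)([Se]c2ccccc2)[C@@H]1CCOCc1ccccc1
F3 | step 10 | 1-{(3R,4R)-4-[2-(benzyloxy)ethyl]-3,5-dimethyl-5-(phenylselanyl)oxolan-3-yl}prop-2-en-1-one | C=CC(=O)[C@@]1(C)COC(C)([Se]c2ccccc2)[C@@H]1CCOCc1ccccc1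
F4 | step 7 | (3R,4R)-4-[2-(benzyloxy)ethyl]-5-methoxy-3,5-dimethyloxolane-3-carbaldehyde | O=C[C@@]1(C)COC(C)(OC)[C@@H]1CCOCc1ccccc1
F5 | step 7 | (1S)-1-{(3R,4R)-4-[2-(benzyloxy)ethyl]-5-methoxy-3,5-dimethyloxolan-3-yl}prop-2-en-1-ol (C2 epimer of 15) | C=C[C@H](O)[C@@]1(C)COC(C)(OC)[C@@H]1CCOCc1ccccc1
F6 | step 7 | 1-{(3R,4R)-4-[2-(benzyloxy)ethyl]-5-methoxy-3,5-dimethyloxolan-3-yl}prop-2-en-1-one | C=CC(=O)[C@@]1(C)COC(C)(OC)[C@@H]1CCOCc1ccccc1
F7 | step 14 | (1R,2R,5S,8R)-8-[2-(benzyloxy)ethyl]-1,5-dimethyl-6-oxabicyclo[3.2.1]octan-2-ol | C(OCC[C@@H]1[C@]2(C)CO[C@@]1(C)CC[C@H]2O)c1ccccc1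
F8 | step 14 | {[(1R,2R,5S,8R)-8-[2-(benzyloxy)ethyl]-1,5-dimethyl-6-oxabicyclo[3.2.1]octan-2-yl]oxy}(tert-butyl)dimethylsilane | C(OCC[C@@H]1[C@]2(C)CO[C@@]1(C)CC[C@H]2O[Si](C)(C)C(C)(C)C)c1ccccc1
F9 | step 14 | 2-[(1R,2R,5S,8R)-2-[(tert-butyldimethylsilyl)oxy]-1,5-dimethyl-6-oxabicyclo[3.2.1]octan-8-yl]ethan-1-ol | OCC[C@@H]1[C@]2(C)CO[C@@]1(C)CC[C@H]2O[Si](C)(C)C(C)(C)C
F10 | step 14 | tert-butyl{[(1R,2R,5S,8R)-8-(2-iodoethyl)-1,5-dimethyl-6-oxabicyclo[3.2.1]octan-2-yl]oxy}dimethylsilane | ICC[C@@H]1[C@]2(C)CO[C@@]1(C)CC[C@H]2O[Si](C)(C)C(C)(C)C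
F11 | step 14 | ethyl (2E)-5-[(1R,2R,5S,8R)-2-[(tert-butyldimethylsilyl)oxy]-1,5-dimethyl-6-oxabicyclo[3.2.1]octan-8-yl]-3-methylpent-2-enoate | CCOC(=O)/C=C(\C)CC[C@@H]1[C@]2(C)CO[C@@]1(C)CC[C@H]2O[Si](C)(C)C(C)(C)C
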